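**Retrosynthetic overview**

1. Feature used: in ring A the unit C18(OAc)–C4(quaternary)–C5(ring-fusion CH)–C6=C7(ring B alkene) is a γ,δ-unsaturated acid at the alcohol oxidation level, which is the retron of a Claisen rearrangement.
2. Key disconnection C4–C5: Ireland–Claisen ring contraction of a ten-membered E-allylic lactone (C18 carboxyl esterified to an allylic oxygen on a sacrificial carbon C7′ bound to C6); this closes ring A first.
3. Ring B second: diene–ene ring-closing metathesis between the C5 vinyl group and a 2-substituted butadiene on C9 (gives C6=C7 and C8=C17), then ketal hydrolysis and Horner–Wadsworth–Emmons olefination (C13=C14).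
4. The lactone comes from macrolactonisation of a seco acid whose C9/C10 pair is set by an earlier acyclic Ireland–Claisen rearrangement with 1,3-chirality transfer from an (R)-allylic carbinol.
5. Carbon sources: geranyl acetate (C1–C6, C10, C18–C20), 5-oxohexanoic acid (C8, C9, C11–C13, C16), MeLi (C17), a vinylstannane (C7), trimethyl phosphonoacetate (C14, C15).

Key step: step 20

Remark 1: labdane numbering is used; C7′ is the oxygen-bearing allylic carbon of the lactone, which is not C7 of the target: it leaves as ethylene in step 23, and C7 comes from the vinyl group added in step 15.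
Remark 2: the methyl-bearing carbon that becomes C4 is carried as a mixture of epimers (drawn without configuration), because step 20 planarises it.
Remark 3 (assumption): in step 9 the alkenyl group is taken as the large substituent of the usual oxazaborolidine model, so the (R)-catalyst is assigned to the (R)-carbinol; if the sense proves opposite, the (S)-catalyst is used.

**Route**

Step 1
Reactants: 1 geranyl acetate
Product: 2 (2E,6E)-8-hydroxy-3,7-dimethylocta-2,6-dien-1-yl acetate
Conditions: SeO2 (0.3 equiv), t-BuOOH (3 equiv), salicylic acid (cat.), CH2Cl2, rt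
Reagents that add atoms: tert-butyl hydroperoxide, CC(C)(C)OO
Why: Allylic oxidation with SeO2 (ene reaction followed by 2,3-sigmatropic shift) takes place at the E-methyl group of the electron-rich terminal alkene, the other alkene being deactivated by the allylic acetate, and gives the E-allylic alcohol whose carbon becomes C18.

Step 2
Reactants: 2 (2E,6E)-8-hydroxy-3,7-dimethylocta-2,6-dien-1-yl acetate
Product: 3 (2E)-8-hydroxy-3,7-dimethyloct-2-en-1-yl acetate (7RS)
Conditions: H2 (50 atm), Ru(OAc)2(rac-BINAP) (1 mol%), MeOH, rt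
Reagents that add atoms: none
Why: Hydroxyl-directed homogeneous hydrogenation should saturate only the alkene of the free allylic alcohol, the acetylated allylic alkene having no coordinating hydroxyl, and the new centre (the later C4) needs no control because step 20 erases it.

Step 3
Reactants: 3 (2E)-8-hydroxy-3,7-dimethyloct-2-en-1-yl acetate
Product: 4 (2E)-8-(tert-butyldimethylsilyloxy)-3,7-dimethyloct-2-en-1-yl acetate
Conditions: t-BuMe2SiCl, imidazole, CH2Cl2, 0 °C to rt
Reagents that add atoms: tert-butyldimethylsilyl chloride, CC(C)(C)[Si](C)(C)Cl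
Why: Standard silylation protects the primary hydroxyl (later C18) so that it survives the organometallic and enolate steps.

Step 4
Reactants: 4 (2E)-8-(tert-butyldimethylsilyloxy)-3,7-dimethyloct-2-en-1-yl acetate
Product: 5 (2E)-8-(tert-butyldimethylsilyloxy)-3,7-dimethyloct-2-en-1-ol
Conditions: K2CO3 (0.2 equiv), MeOH, rt
Reagents that add atoms: none
Why: Base-catalysed transesterification removes the acetate while the alkyl silyl ether is stable to carbonate in methanol.

Step 5
Reactants: 5 (2E)-8-(tert-butyldimethylsilyloxy)-3,7-dimethyloct-2-en-1-ol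
Product: 6 (2E)-8-(tert-butyldimethylsilyloxy)-3,7-dimethyloct-2-enal
Conditions: MnO2 (activated, excess), CH2Cl2, rt
Reagents that add atoms: none
Why: Activated MnO2 oxidises allylic alcohols selectively to enals under neutral conditions that leave the alkene geometry and the silyl ether intact.

Step 6
Reactants: 6 (2E)-8-(tert-butyldimethylsilyloxy)-3,7-dimethyloct-2-enal
Product: 8 (3E)-9-(tert-butyldimethylsilyloxy)-4,8-dimethylnon-3-ene-1,2-diol (racemic carbinol), via hydroxysilane 7 (not isolated)
Conditions: (iPrO)Me2SiCH2MgCl, THF, 0 °C; then KF, KHCO3, 30% H2O2, THF/MeOH, rt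
Reagents that add atoms: (isopropoxydimethylsilyl)methylmagnesium chloride, CC(C)O[Si](C)(C)C[Mg]Cl; hydrogen peroxide, OO
Why: Nucleophilic hydroxymethylation (1,2-Grignard addition to the enal followed by Tamao oxidation of the C–Si bond) adds the sacrificial carbon C7′ and gives the racemic allylic 1,2-diol.

Step 7
Reactants: 8 (3E)-9-(tert-butyldimethylsilyloxy)-4,8-dimethylnon-3-ene-1,2-diol
Product: 9 (3E)-9-(tert-butyldimethylsilyloxy)-1-(tert-butyldiphenylsilyloxy)-4,8-dimethylnon-3-en-2-ol (racemic carbinol)
Conditions: t-BuPh2SiCl (1.05 equiv), imidazole, CH2Cl2, −20 to 0 °C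
Reagents that add atoms: tert-butyldiphenylsilyl chloride, CC(C)(C)[Si](Cl)(c1ccccc1)c1ccccc1
Why: Silylation with the bulky chloride is selective for the primary hydroxyl and leaves the secondary allylic hydroxyl free.

Step 8
Reactants: 9 (3E)-9-(tert-butyldimethylsilyloxy)-1-(tert-butyldiphenylsilyloxy)-4,8-dimethylnon-3-en-2-ol
Product: 10 (3E)-9-(tert-butyldimethylsilyloxy)-1-(tert-butyldiphenylsilyloxy)-4,8-dimethylnon-3-en-2-one
Conditions: MnO2 (activated, excess), CH2Cl2, rt
Reagents that add atoms: none
Why: Allylic oxidation with MnO2 converts the racemic carbinol into the enone so that this centre can be reset under reagent control.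

Step 9
Reactants: 10 (3E)-9-(tert-butyldimethylsilyloxy)-1-(tert-butyldiphenylsilyloxy)-4,8-dimethylnon-3-en-2-one
Product: 11 (2R,3E)-9-(tert-butyldimethylsilyloxy)-1-(tert-butyldiphenylsilyloxy)-4,8-dimethylnon-3-en-2-ol
Conditions: (R)-2-methyl-CBS-oxazaborolidine (0.2 equiv), catecholborane, toluene, −78 °C; then MeOH, H2O
Reagents that add atoms: none
Why: In this Corey–Bakshi–Shibata reduction the oxazaborolidine–borane complex binds the ketone with the trisubstituted alkenyl group as the large substituent and delivers hydride to one face, which by the usual model should give the (R)-carbinol (C6) that fixes all later absolute configuration.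

Step 10
Reactants: 12 5-oxohexanoic acid
Product: 13 4-(2-methyl-1,3-dioxolan-2-yl)butanoic acid
Conditions: 2-ethyl-2-methyl-1,3-dioxolane (solvent), TsOH·H2O (cat.), ethylene glycol (cat.), rt
Reagents that add atoms: 2-ethyl-2-methyl-1,3-dioxolane, CCC1(C)OCCO1
Why: Acid-catalysed dioxolane exchange (transketalisation) masks the ketone without esterifying the carboxylic acid, butanone being the only by-product.

Step 11
Reactants: 11 (2R,3E)-9-(tert-butyldimethylsilyloxy)-1-(tert-butyldiphenylsilyloxy)-4,8-dimethylnon-3-en-2-ol; 13 4-(2-methyl-1,3-dioxolan-2-yl)butanoic acid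
Product: 14 (2R,3E)-9-(tert-butyldimethylsilyloxy)-1-(tert-butyldiphenylsilyloxy)-4,8-dimethylnon-3-en-2-yl 4-(2-methyl-1,3-dioxolan-2-yl)butanoate
Conditions: DCC, DMAP (cat.), CH2Cl2, 0 °C to rt
Reagents that add atoms: none
Why: Steglich esterification acylates the secondary allylic alcohol under neutral conditions without touching the carbinol configuration, the ketal or the silyl ethers.

Step 12
Reactants: 14 (2R,3E)-9-(tert-butyldimethylsilyloxy)-1-(tert-butyldiphenylsilyloxy)-4,8-dimethylnon-3-en-2-yl 4-(2-methyl-1,3-dioxolan-2-yl)butanoate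
Product: 17 (4E)-6-(tert-butyldiphenylsilyloxy)-3-[5-(tert-butyldimethylsilyloxy)-4-methylpentyl]-3-methyl-2-[2-(2-methyl-1,3-dioxolan-2-yl)ethyl]hex-4-enoic acid with C9 and C10 as in the target, via silyl ketene acetal 15 (not isolated), via trimethylsilyl ester 16 (not isolated)
Conditions: LiN(iPr)2, THF/HMPA (4:1), −78 °C; Me3SiCl/Et3N, −78 °C to rt, then 50 °C; H2O work-up
Reagents that add atoms: none
Why: In this Ireland–Claisen rearrangement HMPA-mediated enolisation gives the Z(O)-enolate and hence the (Z)-silyl ketene acetal 15, whose chair transition state keeps the CH2OSi group on C6 equatorial (the axial alternative suffers allylic 1,3-strain with the cis methyl on C10), so that the C6 configuration is relayed to C10 and, through the acetal geometry, to C9, while the new C5=C6 alkene forms E and any C9 epimer from the minor enolate is removed by chromatography.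

Step 13
Reactants: 17 the C8 acid
Product: 18 the corresponding methyl ketone (C8 acetyl group on C9; C9 and C10 as in the target)
Conditions: MeLi (3 equiv), Et2O/THF, 0 °C; inverse quench into H2O, 0 °C
Reagents that add atoms: methyllithium, [Li]C
Why: Addition of an organolithium to the lithium carboxylate stops at the stable geminal dialkoxide, which releases the methyl ketone only on work-up, so over-addition and enolisation at C9 are avoided.

Step 14
Reactants: 18 the methyl ketone
Product: 19 the terminal enol triflate (C8 bears OSO2CF3 and =CH2, the later C17)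
Conditions: KN(SiMe3)2, THF, −78 °C; PhNTf2, −78 to 0 °C
Reagents that add atoms: N-phenylbis(trifluoromethanesulfonimide), O=S(=O)(N(c1ccccc1)S(=O)(=O)C(F)(F)F)C(F)(F)F
Why: Kinetic deprotonation by the hindered amide occurs at the methyl group and not at the congested C9–H, and O-sulfonylation of the enolate gives the 1-alken-2-yl triflate.

Step 15
Reactants: 19 the enol triflate; 20 tributyl(vinyl)stannane
Product: 21 the 2-substituted buta-1,3-diene (C9 bears C(=CH2)CH=CH2)
Conditions: Pd(PPh3)4 (5 mol%), LiCl (3 equiv), THF, 65 °C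
Reagents that add atoms: none
Why: Stille cross-coupling of an alkenyl triflate with a vinylstannane, promoted by chloride, forms the C8–C7 bond with retention of the 1,1-disubstituted alkene and tolerates ketal and silyl ethers.

Step 16
Reactants: 21 the bis-silyl diene
Product: 22 the primary alcohol (C18–OH free, C7′–OSi retained)
Conditions: HF·pyridine, pyridine, THF, 0 °C to rt
Reagents that add atoms: none
Why: Buffered fluoride desilylation cleaves the primary tert-butyldimethylsilyl ether much faster than the tert-butyldiphenylsilyl ether and spares the dioxolane and the diene.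

Step 17
Reactants: 22 the primary alcohol
Product: 23 the C18 carboxylic acid (C7′–OSi retained)
Conditions: TEMPO (0.2 equiv), PhI(OAc)2 (2.2 equiv), MeCN/H2O (1:1), rt
Reagents that add atoms: water, O
Why: Oxoammonium-mediated oxidation takes the primary alcohol through the aldehyde hydrate to the acid under nearly neutral conditions that diene, ketal and silyl ether tolerate.

Step 18
Reactants: 23 the silyl ether acid
Product: 24 the seco acid (C18 CO2H and C7′ allylic OH)
Conditions: Bu4NF/AcOH (1:1), THF, rt
Reagents that add atoms: none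
Why: Fluoride-induced desilylation frees the allylic alcohol, and acetic acid buffering keeps the medium non-basic.

Step 19
Reactants: 24 the seco acid
Product: 25 the ten-membered E-allylic lactone (C18 carbonyl, ring O, C7′, C6=C5, C10, C1, C2, C3, C4; both C4 epimers)
Conditions: 2-methyl-6-nitrobenzoic anhydride, DMAP, Et3N, CH2Cl2, rt, slow addition (final 1 mM)
Reagents that add atoms: none
Why: In this Shiina macrolactonisation the mixed anhydride is transferred by DMAP to the primary allylic hydroxyl under high dilution, and the quaternary C10 together with the trans alkene pre-organises the chain for ten-membered ring closure.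

Step 20
Reactants: 25 the ten-membered lactone
Product: 28 (4S,5S,9R,10S) ring-A vinyl acid (C4 bears CH3 and CO2H; C5 bears the C6=C7′ vinyl group), via silyl ketene acetal 26 (not isolated), via trimethylsilyl ester 27 (not isolated)
Conditions: LiN(iPr)2 (1.5 equiv), Me3SiCl/Et3N, THF/HMPA (4:1), −78 °C; then rt to 60 °C; H2O work-up; recovered 25 is recycled
Reagents that add atoms: none
Why: LiN(iPr)2 removes H4 from either C4 epimer and Me3SiCl traps the enolate as the tetrasubstituted silyl ketene acetal 26, which on warming undergoes a [3,3]-sigmatropic shift through C4, C18, O, C7′, C6 and C5 that forms the C4–C5 bond, breaks the O–C7′ bond and leaves silyl ester 27, hydrolysed on work-up. The closest known reaction type is the Ireland–Claisen ring contraction of macrocyclic allylic lactones to 2-alkenylcycloalkanecarboxylic acids, the oxygen analogue of the Cope rearrangement of E,E-cyclodeca-1,5-dienes. Ring A closes by transannular bond formation across the ten-membered ring (a four-atom ring contraction) through a chair–chair, trans-decalin-like transition state in which the six-atom Claisen array and the forming cyclohexane share the C4–C5 bond. C4 is controlled by the acetal geometry together with the chair mode: with C3 syn to OSi (the Z acetal, ring carbon and ring oxygen trans across C4=C18), C18 and C6 end trans-diequatorial and the C4 methyl and H5 trans-diaxial. C5 is controlled by C10, whose bulky C9 substituent takes the equatorial site of the forming ring so that C20 is axial and anti to H5. The step therefore needs the Z acetal and the chair: HMPA-mediated enolisation is chosen to place the larger α-substituent (ring carbon C3) syn to the enolate oxygen, the E ring alkene is fixed by the substrate, and the bath is held at the lowest temperature that turns over the strained E,E-type acetal so that a geometric isomer, which would give the C4 epimer, is returned as lactone on work-up.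

Step 21
Reactants: 28 the ring-A vinyl acid
Product: 29 (4S,5S,9R,10S) primary alcohol (C18 CH2OH)
Conditions: LiAlH4, THF, 0 °C to reflux; then H2O
Reagents that add atoms: none
Why: Hydride reduction of the hindered neopentyl carboxylic acid gives the C18 alcohol without affecting the ketal, the vinyl group or the diene.

Step 22
Reactants: 29 the primary alcohol
Product: 30 (4S,5S,9R,10S) acetate (C18 CH2OAc)
Conditions: Ac2O, pyridine, DMAP (cat.), CH2Cl2, rt
Reagents that add atoms: acetic anhydride, CC(=O)OC(C)=O
Why: DMAP-catalysed acylation installs the C18 acetate of the target on the neopentyl alcohol.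

Step 23
Reactants: 30 the triene acetate
Product: 31 (4S,5S,9R,10S) bicyclic diene ketal (ring B with C6=C7 and exocyclic C8=C17)
Conditions: second-generation Hoveyda–Grubbs catalyst [RuCl2(H2IMes)(=CH-C6H4-2-OiPr)] (10 mol%), toluene (5 mM), 80 °C
Reagents that add atoms: none
Why: In this ring-closing diene–ene metathesis the catalyst loads on the unhindered terminal CH=CH2 of the butadiene and the vinylcarbene closes onto the C5 vinyl group, held beside it as a trans-diequatorial neighbour on ring A, releasing ethylene (C7′ and the terminal diene carbon) and closing the six-membered ring B as the C6=C7/C8=C17 diene.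

Step 24
Reactants: 31 the bicyclic diene ketal
Product: 32 (4S,5S,9R,10S) methyl ketone (C13=O)
Conditions: PPTS (cat.), acetone/H2O (9:1), 50 °C
Reagents that add atoms: water, O
Why: Mild acid-catalysed ketal hydrolysis unmasks the C13 ketone without cleaving the acetate or isomerising the exocyclic diene.

Step 25
Reactants: 32 the methyl ketone; 33 trimethyl phosphonoacetate
Product: 34 target, methyl (4S,5S,9R,10S,13E)-18-acetoxylabda-6,8(17),13-trien-15-oate
Conditions: NaH, THF, 0 to 50 °C
Reagents that add atoms: none
Why: Horner–Wadsworth–Emmons olefination of the unhindered methyl ketone with the stabilised phosphonate anion should favour the E-trisubstituted enoate, with the ester anti to the larger C12 chain, and any Z isomer is removed by chromatography.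

**Compound list**

1 | geranyl acetate | CC(C)=CCC/C(C)=C/COC(C)=O | starting material
2 | (2E,6E)-8-hydroxy-3,7-dimethylocta-2,6-dien-1-yl acetate | CC(=O)OC/C=C(\C)CC/C=C(\C)CO | intermediate
3 | (2E)-8-hydroxy-3,7-dimethyloct-2-en-1-yl acetate (7RS) | CC(=O)OC/C=C(\C)CCCC(C)CO | intermediate
4 | (2E)-8-(tert-butyldimethylsilyloxy)-3,7-dimethyloct-2-en-1-yl acetate (7RS) | CC(=O)OC/C=C(\C)CCCC(C)CO[Si](C)(C)C(C)(C)C | intermediate
5 | (2E)-8-(tert-butyldimethylsilyloxy)-3,7-dimethyloct-2-en-1-ol (7RS) | OC/C=C(\C)CCCC(C)CO[Si](C)(C)C(C)(C)C | intermediate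
6 | (2E)-8-(tert-butyldimethylsilyloxy)-3,7-dimethyloct-2-enal (7RS) | O=C/C=C(\C)CCCC(C)CO[Si](C)(C)C(C)(C)C | intermediate
7 | (3E)-9-(tert-butyldimethylsilyloxy)-1-[dimethyl(propan-2-yloxy)silyl]-4,8-dimethylnon-3-en-2-ol | CC(C)O[Si](C)(C)CC(O)/C=C(\C)CCCC(C)CO[Si](C)(C)C(C)(C)C | intermediate (not isolated)
8 | (3E)-9-(tert-butyldimethylsilyloxy)-4,8-dimethylnon-3-ene-1,2-diol (2RS,8RS) | OCC(O)/C=C(\C)CCCC(C)CO[Si](C)(C)C(C)(C)C | intermediate
9 | (3E)-9-(tert-butyldimethylsilyloxy)-1-(tert-butyldiphenylsilyloxy)-4,8-dimethylnon-3-en-2-ol (2RS,8RS) | CC(C)(C)[Si](c1ccccc1)(c1ccccc1)OCC(O)/C=C(\C)CCCC(C)CO[Si](C)(C)C(C)(C)C | intermediate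
10 | (3E)-9-(tert-butyldimethylsilyloxy)-1-(tert-butyldiphenylsilyloxy)-4,8-dimethylnon-3-en-2-one (8RS) | CC(C)(C)[Si](c1ccccc1)(c1ccccc1)OCC(=O)/C=C(\C)CCCC(C)CO[Si](C)(C)C(C)(C)C | intermediate
11 | (2R,3E)-9-(tert-butyldimethylsilyloxy)-1-(tert-butyldiphenylsilyloxy)-4,8-dimethylnon-3-en-2-ol (8RS) | CC(C)(C)[Si](c1ccccc1)(c1ccccc1)OC[C@H](O)/C=C(\C)CCCC(C)CO[Si](C)(C)C(C)(C)C | intermediate
12 | 5-oxohexanoic acid | CC(=O)CCCC(=O)O | starting material
13 | 4-(2-methyl-1,3-dioxolan-2-yl)butanoic acid | CC1(CCCC(=O)O)OCCO1 | intermediate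
14 | (2R,3E)-9-(tert-butyldimethylsilyloxy)-1-(tert-butyldiphenylsilyloxy)-4,8-dimethylnon-3-en-2-yl 4-(2-methyl-1,3-dioxolan-2-yl)butanoate | CC(C)(C)[Si](c1ccccc1)(c1ccccc1)OC[C@H](OC(=O)CCCC1(C)OCCO1)/C=C(\C)CCCC(C)CO[Si](C)(C)C(C)(C)C | intermediate
15 | (Z)-trimethylsilyl ketene acetal of 14 (C11 syn to OSi) | CC1(CC/C=C(\O[Si](C)(C)C)O[C@@H](CO[Si](c2ccccc2)(c2ccccc2)C(C)(C)C)/C=C(\C)CCCC(C)CO[Si](C)(C)C(C)(C)C)OCCO1 | intermediate (not isolated)
16 | trimethylsilyl ester of acid 17 | CC(C)(C)[Si](c1ccccc1)(c1ccccc1)OC/C=C/[C@@](C)(CCCC(C)CO[Si](C)(C)C(C)(C)C)[C@@H](C(=O)O[Si](C)(C)C)CCC1(C)OCCO1 | intermediate (not isolated)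
17 | (4E)-6-(tert-butyldiphenylsilyloxy)-3-[5-(tert-butyldimethylsilyloxy)-4-methylpentyl]-3-methyl-2-[2-(2-methyl-1,3-dioxolan-2-yl)ethyl]hex-4-enoic acid, C9 and C10 as in the target | CC(C)(C)[Si](c1ccccc1)(c1ccccc1)OC/C=C/[C@@](C)(CCCC(C)CO[Si](C)(C)C(C)(C)C)[C@@H](C(=O)O)CCC1(C)OCCO1 | intermediate
18 | methyl ketone from 17 (C8 acetyl on C9) | CC(C)(C)[Si](c1ccccc1)(c1ccccc1)OC/C=C/[C@@](C)(CCCC(C)CO[Si](C)(C)C(C)(C)C)[C@@H](C(C)=O)CCC1(C)OCCO1 | intermediate
19 | enol triflate from 18 (C8 bears OSO2CF3 and =CH2) | CC(C)(C)[Si](c1ccccc1)(c1ccccc1)OC/C=C/[C@@](C)(CCCC(C)CO[Si](C)(C)C(C)(C)C)[C@@H](C(=C)OS(=O)(=O)C(F)(F)F)CCC1(C)OCCO1 | intermediate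
20 | tributyl(vinyl)stannane | C=C[Sn](CCCC)(CCCC)CCCC | starting material
21 | bis-silyl 2-substituted buta-1,3-diene (C9 bears C(=CH2)CH=CH2) | CC(C)(C)[Si](c1ccccc1)(c1ccccc1)OC/C=C/[C@@](C)(CCCC(C)CO[Si](C)(C)C(C)(C)C)[C@@H](C(=C)C=C)CCC1(C)OCCO1 | intermediate
22 | C18 primary alcohol, C7′ silyl ether | CC(C)(C)[Si](c1ccccc1)(c1ccccc1)OC/C=C/[C@@](C)(CCCC(C)CO)[C@@H](C(=C)C=C)CCC1(C)OCCO1 | intermediate
23 | C18 carboxylic acid, C7′ silyl ether | CC(C)(C)[Si](c1ccccc1)(c1ccccc1)OC/C=C/[C@@](C)(CCCC(C)C(=O)O)[C@@H](C(=C)C=C)CCC1(C)OCCO1 | intermediate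
24 | seco acid (C18 CO2H, C7′ E-allylic OH) | OC/C=C/[C@@](C)(CCCC(C)C(=O)O)[C@@H](C(=C)C=C)CCC1(C)OCCO1 | intermediate
25 | ten-membered E-allylic lactone, C9 and C10 as in the target, C4 epimer mixture | O=C1OC/C=C/[C@@](C)(CCCC1C)[C@@H](C(=C)C=C)CCC2(C)OCCO2 | intermediate
26 | (Z)-trimethylsilyl ketene acetal of 25 (C3 syn to OSi, anti to ring O) | C/C1=C(/O[Si](C)(C)C)OC/C=C/[C@@](C)(CCC1)[C@@H](C(=C)C=C)CCC2(C)OCCO2 | intermediate (not isolated)
27 | trimethylsilyl ester of acid 28 | C=C[C@@H]1[C@@](C)(C(=O)O[Si](C)(C)C)CCC[C@@]1(C)[C@@H](C(=C)C=C)CCC2(C)OCCO2 | intermediate (not isolated)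
28 | (4S,5S,9R,10S) ring-A vinyl acid | C=C[C@@H]1[C@@](C)(C(=O)O)CCC[C@@]1(C)[C@@H](C(=C)C=C)CCC2(C)OCCO2 | intermediate
29 | (4S,5S,9R,10S) ring-A vinyl alcohol | C=C[C@@H]1[C@@](C)(CO)CCC[C@@]1(C)[C@@H](C(=C)C=C)CCC2(C)OCCO2 | intermediate
30 | (4S,5S,9R,10S) ring-A vinyl acetate | C=C[C@@H]1[C@@](C)(COC(C)=O)CCC[C@@]1(C)[C@@H](C(=C)C=C)CCC2(C)OCCO2 | intermediate
31 | (4S,5S,9R,10S) bicyclic diene ketal | C=C1C=C[C@@H]2[C@@](C)(COC(C)=O)CCC[C@@]2(C)[C@@H]1CCC1(C)OCCO1 | intermediate
32 | (4S,5S,9R,10S) bicyclic diene methyl ketone | C=C1C=C[C@@H]2[C@@](C)(COC(C)=O)CCC[C@@]2(C)[C@@H]1CCC(C)=O | intermediate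
33 | trimethyl phosphonoacetate | COC(=O)CP(=O)(OC)OC | starting material
34 | methyl (4S,5S,9R,10S,13E)-18-acetoxylabda-6,8(17),13-trien-15-oate | C=C1C=C[C@@H]2[C@@](C)(COC(C)=O)CCC[C@@]2(C)[C@@H]1CC/C(C)=C/C(=O)OC | target

**Step count**

Total: 25 steps. Longest linear sequence: 24 steps (1 to 34 through steps 1–9 and 11–25); step 10 is the one-step side branch.

**Steps most likely to fail**

Step 20 (key ring contraction). The enolisation may place ring carbon C3 syn to the ring oxygen, and this geometric isomer of the acetal would rearrange through a cis-decalin-like chair to the C4 epimer. The shift may also be slowed by crowding between C4 and C10, so that fragmentation of the lactone enolate competes. Fallback: form C4–C5 by intramolecular enolate alkylation, in which the enolate carbon is exocyclic to the forming ring and its geometry no longer matters. It sets out from seco acid 24, bypasses steps 19–21 and rejoins the route at alcohol 29.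
- Me3SiCHN2 in MeOH/toluene gives the hydroxy methyl ester F1.
- MeSO2Cl, LiCl and 2,4,6-collidine in DMF convert the allylic alcohol into the primary allylic chloride F2.
- KN(SiMe3)2 in THF (−78 to 0 °C) should close ring A by 6-exo SN2′ displacement, C4 attacking C5 and chloride leaving from C7′, to give the ring-A methyl ester F3. In the chair, the potassium enolate unit, C6 and the C9 substituent should all be equatorial, which gives the same C4/C5 configuration.
- LiAlH4 in THF reduces F3 to alcohol 29.

Step 19 (macrolactonisation). Intermolecular esterification to dimers and oligomers may outrun closure of the strained ten-membered ring, or acyl transfer from the α-branched mixed anhydride may be too slow. Fallback: activate the alcohol instead of the acid. It sets out from seco acid 24 and returns at lactone 25. Mitsunobu macrolactonisation (PPh3, diisopropyl azodicarboxylate, toluene, high dilution) lets the carboxylate displace the oxyphosphonium group at the primary allylic carbon C7′ in an SN2 reaction, so the hindrance at the acyl carbon is irrelevant. This fallback makes no new compound (entry F0).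

Step 2 (directed hydrogenation). Chemoselectivity may be lost through saturation of the acetoxy-bearing alkene, allylic C–O hydrogenolysis or isomerisation of the allylic alcohol to the aldehyde, or turnover may stall with the 2-methyl-substituted allylic alcohol. Fallback: replace coordination control by polarity control. It sets out from 2 and returns at 3.
- MnO2 in CH2Cl2 oxidises 2 to the enal (2E,6E)-3,7-dimethyl-8-oxoocta-2,6-dien-1-yl acetate F4.
- Catalytic [(Ph3P)CuH]6 with PhMe2SiH in toluene reduces only the conjugated alkene by 1,4-hydride addition and gives, after hydrolysis of the silyl enol ether, the saturated aldehyde (2E)-3,7-dimethyl-8-oxooct-2-en-1-yl acetate F5.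
- NaBH4 in MeOH at 0 °C reduces the aldehyde to 3.

Further compounds
F1 | step 20 | methyl ester of seco acid 24 (C7′ allylic OH free) | OC/C=C/[C@@](C)(CCCC(C)C(=O)OC)[C@@H](C(=C)C=C)CCC1(C)OCCO1
F2 | step 20 | allylic chloride of F1 (C7′–Cl) | ClC/C=C/[C@@](C)(CCCC(C)C(=O)OC)[C@@H](C(=C)C=C)CCC1(C)OCCO1
F3 | step 20 | (4S,5S,9R,10S) ring-A vinyl methyl ester | C=C[C@@H]1[C@@](C)(C(=O)OC)CCC[C@@]1(C)[C@@H](C(=C)C=C)CCC2(C)OCCO2
F0 | step 19 | none | none
F4 | step 2 | (2E,6E)-3,7-dimethyl-8-oxoocta-2,6-dien-1-yl acetate | CC(=O)OC/C=C(\C)CC/C=C(\C)C=O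
F5 | step 2 | (2E)-3,7-dimethyl-8-oxooct-2-en-1-yl acetate (7RS) | CC(=O)OC/C=C(\C)CCCC(C)C=O
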